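The synthesis rests on disconnecting the lactone at the C1(carbonyl)–C7a(aryl) bond. The feature exploited is that the lactone oxygen O2 sits on the benzylic stereocentre C3, which is attached to C3a, the ring carbon ortho to C7a. A carbonyl carbon parked on O2 as a methyl carbonate therefore reaches C7a through a five-membered transition state. The precursor is the (S)-benzylic methyl carbonate of a 2-bromo-3,5-dimethoxyphenyl carbinol carrying the silyl-protected (S)-13-hydroxytetradecyl chain. Bromine–lithium exchange at C7a triggers a Parham-type 5-exo-trig cycloacylation that forms the aryl–carbonyl bond and the phthalide ring in one operation, and the acidic quench frees the C13′ alcohol.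

Key step: step 5

Assumption: 2-bromo-3,5-dimethoxybenzaldehyde (6) is taken as a catalogue compound.

Step 1
Reactants: 1 11-bromoundec-1-ene; 2 (S)-2-methyloxirane
Product: 4 (S)-tetradec-13-en-2-ol, via undec-10-enylmagnesium bromide 3 (not isolated)
Conditions: Mg, THF, rt; CuBr·SMe2 (10 mol%), 2, −30 to 0 °C; aq. NH4Cl
Reagents that add atoms: none
Why: Copper-catalysed Grignard opening of a terminal epoxide occurs at the unsubstituted CH2 of 2, so the carbinol stereocentre of 4 is the untouched (S) centre of the epoxide.

Step 2
Reactants: 4 (S)-tetradec-13-en-2-ol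
Product: 5 (S)-tert-butyldimethyl(tetradec-13-en-2-yloxy)silane
Conditions: TBSCl, imidazole, DMF, rt
Reagents that add atoms: tert-butyldimethylsilyl chloride (TBSCl), CC(C)(C)[Si](C)(C)Cl
Why: Standard silylation of a secondary alcohol masks the hydroxyl for the organometallic steps without touching the stereocentre.

Step 3
Reactants: 5 (S)-tert-butyldimethyl(tetradec-13-en-2-yloxy)silane (3 equiv); 6 2-bromo-3,5-dimethoxybenzaldehyde
Product: 9 (1S,14S)-1-(2-bromo-3,5-dimethoxyphenyl)-14-[(tert-butyldimethylsilyl)oxy]pentadecan-1-ol, via alkyldiethylborane 7 (not isolated), via dialkylzinc 8 (not isolated)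
Conditions: Et2BH (from BH3·SMe2 and Et3B), Et2O, 0 °C to rt; Et2Zn (neat), 0 °C, then vacuum; 6, Ti(OiPr)4, (1R,2R)-1,2-bis(trifluoromethanesulfonamido)cyclohexane (8 mol%), toluene, −20 °C
Reagents that add atoms: none
Why: Anti-Markovnikov hydroboration, boron–zinc exchange and catalytic asymmetric dialkylzinc addition (Knochel protocol) join chain and arene, and the (1R,2R)-bis(sulfonamide)/Ti(OiPr)4 catalyst should deliver the alkyl group to the Si face of the aldehyde to set the (S)-carbinol, independent of the remote C14 centre.

Step 4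
Reactants: 9 (1S,14S)-1-(2-bromo-3,5-dimethoxyphenyl)-14-[(tert-butyldimethylsilyl)oxy]pentadecan-1-ol
Product: 10 (1S,14S)-1-(2-bromo-3,5-dimethoxyphenyl)-14-[(tert-butyldimethylsilyl)oxy]pentadecyl methyl carbonate
Conditions: ClCO2Me, pyridine, DMAP (cat.), CH2Cl2, 0 °C to rt
Reagents that add atoms: methyl chloroformate, COC(=O)Cl
Why: DMAP-catalysed O-acylation places the future lactone carbonyl on the benzylic oxygen without breaking the C–O bond, so the C1 configuration is retained.

Step 5
Reactants: 10 (1S,14S)-1-(2-bromo-3,5-dimethoxyphenyl)-14-[(tert-butyldimethylsilyl)oxy]pentadecyl methyl carbonate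
Product: 14 (S)-3-[(S)-13-hydroxytetradecyl]-5,7-dimethoxyisobenzofuran-1(3H)-one, via aryllithium 11 (not isolated), via tetrahedral lithium alkoxide 12 (not isolated), via silyl-protected phthalide 13 (not isolated)
Conditions: n-BuLi (1.05 equiv), THF, −100 to −78 °C; then HCl/MeOH, −78 °C to rt
Reagents that add atoms: none
Why: Bromine–lithium exchange gives aryllithium 11, which adds to the tethered carbonate carbonyl to form the aryl–carbonyl bond and tetrahedral alkoxide 12; loss of LiOMe gives lactone 13, and the methanolic HCl quench cleaves the silyl ether to 14. The closest known reaction type is the Parham cyclisation, that is, halogen–lithium exchange followed by intramolecular acylation of the aryllithium by an ester or carbamate, with the 1,4 O-to-C acyl shift of o-lithiobenzyl carbamates as nearest relative. The five-membered lactone ring closes in the 5-exo-trig mode. No stereocentre is created: C3 should keep its (S) configuration because neither its C–O nor its C–H bond is touched and only LiOMe, too weak a base to deprotonate C3–H at −78 °C, is released, while the C13′ centre is remote. The step needs exchange to outrun butyl attack on the carbonyl and benzylic deprotonation, which the low temperature, the ortho-methoxy-assisted exchange and the low electrophilicity of a carbonate should secure. It also needs exocyclic collapse of 12, favoured by irreversible methoxide loss and the stability of the phthalide, and the site of ring closure is fixed by the bromine at the carbon between the side chain and a methoxy group.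

Compound list
1 | 11-bromoundec-1-ene | C=CCCCCCCCCCBr | starting material
2 | (S)-2-methyloxirane ((S)-propylene oxide) | C[C@H]1CO1 | starting material
3 | undec-10-enylmagnesium bromide | C=CCCCCCCCCC[Mg]Br | intermediate
4 | (S)-tetradec-13-en-2-ol | C[C@H](O)CCCCCCCCCCC=C | intermediate
5 | (S)-tert-butyldimethyl(tetradec-13-en-2-yloxy)silane | C[C@H](O[Si](C)(C)C(C)(C)C)CCCCCCCCCCC=C | intermediate
6 | 2-bromo-3,5-dimethoxybenzaldehyde | COc1cc(OC)c(Br)c(C=O)c1 | starting material
7 | diethyl[(13S)-13-[(tert-butyldimethylsilyl)oxy]tetradecyl]borane | CCB(CC)CCCCCCCCCCCC[C@H](C)O[Si](C)(C)C(C)(C)C | intermediate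
8 | bis[(13S)-13-[(tert-butyldimethylsilyl)oxy]tetradecyl]zinc | CC(C)(C)[Si](C)(C)O[C@@H](C)CCCCCCCCCCCC[Zn]CCCCCCCCCCCC[C@H](C)O[Si](C)(C)C(C)(C)C | intermediate
9 | (1S,14S)-1-(2-bromo-3,5-dimethoxyphenyl)-14-[(tert-butyldimethylsilyl)oxy]pentadecan-1-ol | COc1cc(OC)c(Br)c(c1)[C@@H](O)CCCCCCCCCCCC[C@H](C)O[Si](C)(C)C(C)(C)C | intermediate
10 | (1S,14S)-1-(2-bromo-3,5-dimethoxyphenyl)-14-[(tert-butyldimethylsilyl)oxy]pentadecyl methyl carbonate | COc1cc(OC)c(Br)c(c1)[C@@H](OC(=O)OC)CCCCCCCCCCCC[C@H](C)O[Si](C)(C)C(C)(C)C | intermediate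
11 | {2-[(1S,14S)-14-[(tert-butyldimethylsilyl)oxy]-1-(methoxycarbonyloxy)pentadecyl]-4,6-dimethoxyphenyl}lithium | COc1cc(OC)c([Li])c(c1)[C@@H](OC(=O)OC)CCCCCCCCCCCC[C@H](C)O[Si](C)(C)C(C)(C)C | intermediate
12 | lithium (3S)-3-[(S)-13-[(tert-butyldimethylsilyl)oxy]tetradecyl]-1,5,7-trimethoxy-1,3-dihydroisobenzofuran-1-olate (C1 unspecified) | COc1cc(OC)c2c(c1)[C@H](CCCCCCCCCCCC[C@H](C)O[Si](C)(C)C(C)(C)C)OC2(OC)O[Li] | intermediate
13 | (S)-3-[(S)-13-[(tert-butyldimethylsilyl)oxy]tetradecyl]-5,7-dimethoxyisobenzofuran-1(3H)-one | COc1cc(OC)c2c(c1)[C@H](CCCCCCCCCCCC[C@H](C)O[Si](C)(C)C(C)(C)C)OC2=O | intermediate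
14 | (S)-3-[(S)-13-hydroxytetradecyl]-5,7-dimethoxyisobenzofuran-1(3H)-one | COc1cc(OC)c2c(c1)[C@H](CCCCCCCCCCCC[C@H](C)O)OC2=O | target

Total step count: 5. Longest linear sequence: 5 steps (1 to 14 through steps 1–5).

Steps most likely to fail

Step 5. Butyl addition to the carbonate, or to the lactone once formed, may compete with exchange, and the aryllithium may be protonated before it cyclises (net debromination). The fallback sets out from 9 and returns at 13: palladium-catalysed carbonylative lactonisation of the free bromo alcohol (Pd(OAc)2, dppf, CO 1 atm, Et3N, DMF, 100 °C) should give the silyl-protected phthalide 13 without any organolithium. Separate desilylation with HCl/MeOH at rt then gives 14. This fallback makes no compound outside the list (F0).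

Step 3. Boron–zinc exchange may be incomplete, and facial selectivity of alkyl transfer to the ortho-bromo aldehyde may be poor, which would erode the C1 configuration to an epimer mixture that is hard to separate. The fallback sets out from 8 and 6 and returns at 9, moving stereocontrol from C–C bond formation to ketone reduction. Zinc reagent 8 is added to 6 with an achiral promoter (2-(dimethylamino)ethanol, 10 mol%, toluene, 0 °C) to give the C1-epimeric carbinol F1. Dess–Martin periodinane in CH2Cl2 oxidises it to aryl ketone (S)-1-(2-bromo-3,5-dimethoxyphenyl)-14-[(tert-butyldimethylsilyl)oxy]pentadecan-1-one F2. Corey–Bakshi–Shibata reduction with (R)-2-methyl-CBS-oxazaborolidine and BH3·SMe2 in THF at −20 °C, with the aryl group as the large substituent, should then give the (S)-carbinol 9.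

Step 1. Wurtz-type homocoupling during Grignard formation and bromide opening of the epoxide to a bromohydrin may lower the conversion to 4. The fallback sets out from 1 and returns at 4, replacing the Grignard reagent by a sulfone-stabilised carbanion. Displacement with PhSO2Na in DMF gives (undec-10-en-1-ylsulfonyl)benzene F3. Deprotonation with n-BuLi in THF at −78 °C gives the α-lithio sulfone F4, which opens 2 at CH2 in the presence of BF3·OEt2 to give (2S)-4-(phenylsulfonyl)tetradec-13-en-2-ol F5. Reductive desulfonylation with sodium amalgam (Na/Hg, Na2HPO4, MeOH, −20 °C) gives 4.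

Further compounds
F0 | step 5 | none | none
F1 | step 3 | (14S)-1-(2-bromo-3,5-dimethoxyphenyl)-14-[(tert-butyldimethylsilyl)oxy]pentadecan-1-ol, C1 epimer mixture | COc1cc(OC)c(Br)c(c1)C(O)CCCCCCCCCCCC[C@H](C)O[Si](C)(C)C(C)(C)C
F2 | step 3 | (S)-1-(2-bromo-3,5-dimethoxyphenyl)-14-[(tert-butyldimethylsilyl)oxy]pentadecan-1-one | COc1cc(OC)c(Br)c(c1)C(=O)CCCCCCCCCCCC[C@H](C)O[Si](C)(C)C(C)(C)C
F3 | step 1 | (undec-10-en-1-ylsulfonyl)benzene | C=CCCCCCCCCCS(=O)(=O)c1ccccc1
F4 | step 1 | [1-(phenylsulfonyl)undec-10-en-1-yl]lithium | C=CCCCCCCCCC([Li])S(=O)(=O)c1ccccc1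
F5 | step 1 | (2S)-4-(phenylsulfonyl)tetradec-13-en-2-ol, C4 epimer mixture | C[C@H](O)CC(CCCCCCCCC=C)S(=O)(=O)c1ccccc1
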